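## Retrosynthetic overview

1. The target is a CH2-bridged pair of acylfilicinic acids. The bridge is cut by a retro-Michael step into the Mannich base 8 of ring A (the acetyl ring) and butanoylfilicinic acid 10 (ring B).
2. Ring B is opened, as in the polyketide biosynthesis of acylphloroglucinols, at the bond between the ring carbon that carries the butanoyl group and the neighbouring C–OH carbon (the one that also neighbours the bridge-bearing carbon). The forward reaction is a Claisen cyclisation of the linear tetraketide ester 5 through its acylketene.
3. Enabling feature: in ring B the C(CH3)2 carbon sits between two carbonyl carbons and cannot enolise. Chain 5 therefore holds two insulated 1,3-dicarbonyl units, with the future butanoyl-bearing carbon as the doubly activated CH2 of a β-diketone six atoms from the ester carbon. The same gem-dimethyl group shuts off the aldol (orsellinate-type) and pyranone channels.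
4. Chain 5 comes from methyl 2,2-dimethylacetoacetate 1 by two Claisen-type acylations (butanoyl chloride, then tert-butyl acetate). Ring A comes from phloroacetophenone 6 by geminal C-methylation and a Mannich reaction.
5. Ring order: ring A first (the carbocycle of 6, dearomatised in step 3); ring B last, closed in step 5 and bridged to ring A in the same flask.

Key step: step 5

Remark on the chemistry: all polycarbonyl compounds are drawn as one tautomer (7, 8, 10 and 12 as the dienol form of the target SMILES) although they exist as mixtures of enol forms; the target has no stereocentre, so no step has to set configuration.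

## Route

Step 1
Reactants: 1 methyl 2,2-dimethyl-3-oxobutanoate; 2 butanoyl chloride
Product: 3 methyl 2,2-dimethyl-3,5-dioxooctanoate
Conditions: 1 (2.0 equiv), LiN(SiMe3)2 (2.0 equiv), toluene–THF, −78 °C; then 2 (1.0 equiv), −78 → 0 °C; 1 M HCl; excess 1 removed under vacuum
Reagents that add atoms: none
Why: C-acylation of a ketone lithium enolate by an acid chloride (Claisen-type acylation) should work because 1 can enolise only at its acetyl CH3 (C2 is quaternary) and the second equivalent of enolate takes the acidic proton of the new β-diketone, so 3 is not acylated again.

Step 2
Reactants: 3 methyl 2,2-dimethyl-3,5-dioxooctanoate; 4 tert-butyl acetate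
Product: 5 tert-butyl 4,4-dimethyl-3,5,7-trioxodecanoate
Conditions: 4 (4.0 equiv), LiN(i-Pr)2 (4.0 equiv), THF, −78 °C; then 3, −78 → −20 °C; cold 1 M HCl; used crude
Reagents that add atoms: none
Why: In this crossed Claisen condensation the first equivalent of LiCH2CO2t-Bu turns the β-diketone of 3 into its lithium enolate and so masks both ketones, the non-enolisable methyl ester is the only acceptor, and deprotonation of the new β-keto ester pulls the condensation forward.

Step 3
Reactants: 6 1-(2,4,6-trihydroxyphenyl)ethan-1-one (phloroacetophenone)
Product: 7 acetylfilicinic acid (2-acetyl-3,5-dihydroxy-6,6-dimethylcyclohexa-2,4-dien-1-one)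
Conditions: NaOMe (3.0 equiv), MeI (2.2 equiv), MeOH, 0 °C → rt; 1 M HCl; crystallisation
Reagents that add atoms: iodomethane, CI
Why: Dearomatising geminal C-methylation of a phloroglucinolate (the classical filicinic acid synthesis) should put both methyl groups on one ring carbon, and the stoichiometry of about two equivalents of MeI limits tri- and tetramethylation.

Step 4
Reactants: 7 acetylfilicinic acid
Product: 8 2-acetyl-4-[(dimethylamino)methyl]-3,5-dihydroxy-6,6-dimethylcyclohexa-2,4-dien-1-one (Mannich base, an inner salt)
Conditions: 7 added slowly to CH2(NMe2)2 (1.05 equiv), MeCN, 0 °C → rt; concentrate, triturate with Et2O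
Reagents that add atoms: bis(dimethylamino)methane, CN(C)CN(C)C
Why: In this Mannich reaction the acidic trione protonates the aminal, the enol attacks CH2=NMe2+ at the only free ring carbon, and the product separates as an inner salt, which should keep it from reacting on to the symmetrical methylene-bis compound.

Step 5
Reactants: 5 tert-butyl 4,4-dimethyl-3,5,7-trioxodecanoate; 8 Mannich base of acetylfilicinic acid
Product: 12 albaspidin AB (the target), via acylketene 9 (not isolated), via butanoylfilicinic acid 10 (not isolated), via methylidene trione 11 (not isolated)
Conditions: 5, DBU (1,8-diazabicyclo[5.4.0]undec-7-ene, 1.1 equiv), toluene (0.05 M), 110 °C; then cool to 60 °C, add 8 (1.0 equiv) in MeCN, 60 °C; 1 M HCl; crystallisation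
Reagents that add atoms: none
Why: One equivalent of DBU ionises only the β-diketone of 5; at 110 °C the un-ionised tert-butyl β-keto ester end loses tert-butanol to acylketene 9, the diketonate carbon (C6 of the chain, which carries the butanoyl group) adds to the ketene carbon (C1), and tautomerisation gives the amidinium salt of 10; added 8 then loses dimethylamine to the exocyclic enone 11, which 10 captures by Michael addition. The closest known reaction types are the biomimetic Claisen cyclisation of 3,5,7-triketo esters to acylphloroglucinols (the C6-to-C1 ring closure of polyketide synthases, with 9 in the role of the enzyme-bound thioester), the thermal release of acylketenes from tert-butyl β-keto esters, and the Mannich-base route to unsymmetrical methylene-bis(acylphloroglucinols). Ring B closes in a 6-(enolexo)-exo-dig mode at the ketene carbonyl (6-exo-trig if the ester is attacked directly), helped by the geminal dimethyl group on the tether. No stereocentre is formed. C- over O-acylation is needed and should be secured thermodynamically, because the O-acylated enol lactone is a β-keto enol ester that reverts to 9 under the conditions while the C-acylated trione is removed as its stabilised anion; the aldol channel is closed because the butanoyl ketone is tied up in the diketonate while the ester α-carbon stays un-ionised, and no alkoxide is present to cleave the non-enolisable C(=O)–C(CH3)2–C(=O) unit. In the bridging, adding 8 only after ring closure ensures that 11 meets 10 alone, whose single ring CH between the two enol carbons fixes the site of the CH2 link.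

## Compound list

1 | methyl 2,2-dimethyl-3-oxobutanoate | CC(=O)C(C)(C)C(=O)OC | starting material
2 | butanoyl chloride | CCCC(=O)Cl | starting material
3 | methyl 2,2-dimethyl-3,5-dioxooctanoate | CCCC(=O)CC(=O)C(C)(C)C(=O)OC | intermediate
4 | tert-butyl acetate | CC(=O)OC(C)(C)C | starting material
5 | tert-butyl 4,4-dimethyl-3,5,7-trioxodecanoate | CCCC(=O)CC(=O)C(C)(C)C(=O)CC(=O)OC(C)(C)C | intermediate
6 | 1-(2,4,6-trihydroxyphenyl)ethan-1-one (phloroacetophenone) | CC(=O)c1c(O)cc(O)cc1O | starting material
7 | acetylfilicinic acid, 2-acetyl-3,5-dihydroxy-6,6-dimethylcyclohexa-2,4-dien-1-one | CC(=O)C1=C(O)C=C(O)C(C)(C)C1=O | intermediate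
8 | 2-acetyl-4-[(dimethylamino)methyl]-3,5-dihydroxy-6,6-dimethylcyclohexa-2,4-dien-1-one (Mannich base) | CC(=O)C1=C(O)C(CN(C)C)=C(O)C(C)(C)C1=O | intermediate
9 | 4,4-dimethyldec-1-ene-1,3,5,7-tetrone (acylketene) | CCCC(=O)CC(=O)C(C)(C)C(=O)C=C=O | intermediate
10 | butanoylfilicinic acid, 2-butanoyl-3,5-dihydroxy-6,6-dimethylcyclohexa-2,4-dien-1-one | CCCC(=O)C1=C(O)C=C(O)C(C)(C)C1=O | intermediate
11 | 2-acetyl-3-hydroxy-6,6-dimethyl-4-methylidenecyclohex-2-ene-1,5-dione (methylidene trione) | CC(=O)C1=C(O)C(=C)C(=O)C(C)(C)C1=O | intermediate
12 | albaspidin AB, 2-acetyl-4-[(5-butanoyl-2,6-dihydroxy-3,3-dimethyl-4-oxocyclohexa-1,5-dien-1-yl)methyl]-3,5-dihydroxy-6,6-dimethylcyclohexa-2,4-dien-1-one (no stereocentre) | CCCC(=O)C1=C(O)C(CC2=C(O)C(C)(C)C(=O)C(C(C)=O)=C2O)=C(O)C(C)(C)C1=O | target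

## Step count and risks

Total step count: 5. Longest linear sequence: 3 steps (1 → 3 → 5 → 12, or 6 → 7 → 8 → 12).

Steps most likely to fail:

**Step 5 (ring closure and bridging in one flask).** The diketonate may be acylated on oxygen and rest as the enol-lactone anion instead of funnelling to the C-acylated trione. During the bridging the two halves may also exchange partners by retro-Michael/Michael equilibration under base, which would give the two symmetrical dimers. The fallback sets out from 5. Heating 5 with methanol (20 equiv) in toluene at 110 °C in a sealed tube should exchange the ester, through 9, to methyl 4,4-dimethyl-3,5,7-trioxodecanoate F1. F1 would then be cyclised by a magnesium-templated Claisen condensation of the polyanion (Mg(OMe)2, MeOH, reflux; then 1 M HCl), which comes back to the route at 10, now isolated and purified. Compounds 10 and 8 are finally joined in a separate, base-free operation (MeCN, 60 °C) through 11 to give 12.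

**Step 2 (Claisen condensation at a neopentyl-type ester of an anionic substrate).** The ester carbon, flanked by the quaternary carbon and close to the negative charge of the diketonate, may be attacked too slowly, so that the ester enolate is lost by proton transfer and self-condensation on warming. The fallback sets out from 3. Compound 3 would be closed to the neutral enol lactone 3,3-dimethyl-6-propyl-2H-pyran-2,4(3H)-dione F2 (p-toluenesulfonic acid cat., toluene, reflux, methanol distilled off). The enol-ester carbonyl of F2 is a much better acyl donor and should be opened by LiCH2CO2t-Bu (2.2 equiv, THF, −78 °C) in a ring-opening Claisen condensation that releases the diketonate and comes back to the route at 5.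

**Step 3 (geminal C-methylation).** Under- and over-methylation (mono-, tri- and tetramethyl products) and some O-methylation may give a mixture from which 7 is hard to separate. The fallback sets out from 1 and builds ring A de novo by the chemistry used for ring B. The lithium enolate of 1 (LiN(SiMe3)2, toluene–THF, −78 °C) and acetyl chloride should give methyl 2,2-dimethyl-3,5-dioxohexanoate F3. Claisen condensation with LiCH2CO2t-Bu would give tert-butyl 4,4-dimethyl-3,5,7-trioxooctanoate F4. DBU in toluene at 110 °C should then close the ring through the acylketene 4,4-dimethyloct-1-ene-1,3,5,7-tetrone F5 and come back to the route at 7.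

## Further compounds

F1 | step 5 | methyl 4,4-dimethyl-3,5,7-trioxodecanoate | CCCC(=O)CC(=O)C(C)(C)C(=O)CC(=O)OC
F2 | step 2 | 3,3-dimethyl-6-propyl-2H-pyran-2,4(3H)-dione | CCCC1=CC(=O)C(C)(C)C(=O)O1
F3 | step 3 | methyl 2,2-dimethyl-3,5-dioxohexanoate | CC(=O)CC(=O)C(C)(C)C(=O)OC
F4 | step 3 | tert-butyl 4,4-dimethyl-3,5,7-trioxooctanoate | CC(=O)CC(=O)C(C)(C)C(=O)CC(=O)OC(C)(C)C
F5 | step 3 | 4,4-dimethyloct-1-ene-1,3,5,7-tetrone | CC(=O)CC(=O)C(C)(C)C(=O)C=C=O
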